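**Plan**

- Locants: C1 spiro carbon; C2, C3 cyclopentane CH2; C4 methyl-bearing quaternary carbon; C5 the O–CH; C6=C7 the ring alkene (isopropyl on C7); C10 the ring CH–CH3; C9′ benzylic CH; O1 pyran oxygen; ArC5–ArC8 arene carbons in chroman order.
- Retrosynthesis: remove the two formyl groups (Rieche) and take C6=C7 back to a C6 ketone (via its enol triflate); cut C1–C2 and O1–C5 together (one base cascade); cut C5–C1 (oxocarbenium ion + menthone enol silane); cut C9′–C4 and C5–O (o-quinone methide hetero-Diels–Alder with 4-methyl-2,3-dihydrofuran).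
- Enabling feature: once C6 is a ketone, spiro C1 is its α-carbon and O-bearing C5 its β-carbon, so C5=C1–C6=O is a 2-alkylidenecyclohexanone. The phenol oxygen adds to C5, and the enolate thereby formed at C1 displaces iodide from C2 on the two-carbon arm of C4.
- Forward: arene + dihydrofuran give the furo-chroman acetal (C9′, C4); union with the cyclohexanone at C5; acylative opening of the tetrahydrofuran; the cascade closes the pyran and then the cyclopentane (spiro centre); enol triflate, formylation, demethylation and triflate reduction finish.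
- Stereochemistry: C10 from (−)-menthone; C9′/C4 relative configuration from the endo cycloaddition; C5 and C1 in the cascade, steered by C4 (cis ring fusion) and C10 (attack anti to methyl).

Key step: step 8

Remark: the cycloadduct of step 4 is racemic and is joined to enantiopure menthone, so from step 6 on each intermediate is accompanied by the diastereomer that stems from the mirror-image cycloadduct, until the two series are separated by chromatography after step 8; the SMILES show the series that leads to the target.

**Route**

Step 1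
Reactants: 1 3-methyldihydrofuran-2(3H)-one (α-methyl-γ-butyrolactone, racemic)
Product: 2 3-methyltetrahydrofuran-2-ol (lactol, mixture of stereoisomers)
Conditions: i-Bu2AlH (1.05 equiv), CH2Cl2, −78 °C
Reagents that add atoms: none
Why: Partial reduction of a lactone to the lactol by i-Bu2AlH at low temperature is standard, because the aluminium hemiacetal survives until work-up; the stereocentre is lost in step 2.

Step 2
Reactants: 2 3-methyltetrahydrofuran-2-ol
Product: 3 4-methyl-2,3-dihydrofuran
Conditions: MsCl, Et3N, CH2Cl2, −20 °C → reflux; fractional distillation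
Reagents that add atoms: none
Why: Mesylation of the lactol hydroxyl and elimination (the only β-hydrogen sits on the methyl-bearing carbon) should give the cyclic enol ether, the usual lactol-to-dihydrofuran dehydration.

Step 3
Reactants: 4 2-hydroxy-4,6-dimethoxybenzaldehyde
Product: 5 tert-butyl (2-formyl-3,5-dimethoxyphenyl) carbonate
Conditions: Boc2O, i-Pr2NEt, DMAP (cat.), THF, rt
Reagents that add atoms: di-tert-butyl dicarbonate, CC(C)(C)OC(=O)OC(=O)OC(C)(C)C
Why: DMAP-catalysed O-acylation of the phenol installs the migrating carbonate needed for low-temperature o-quinone methide generation.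

Step 4
Reactants: 5 tert-butyl (2-formyl-3,5-dimethoxyphenyl) carbonate; 6 isobutylmagnesium bromide; 3 4-methyl-2,3-dihydrofuran
Product: 8 rac-(3aR,4R,9aS)-4-isobutyl-5,7-dimethoxy-3a-methyl-2,3,3a,9a-tetrahydro-4H-furo[2,3-b]chromene (cis-fused acetal; isobutyl cis to the furan ring; trans to the methyl group), via ortho-quinone methide 7 (not isolated)
Conditions: 6 (1.05 equiv), 3 (4 equiv), Et2O/THF, −78 °C → rt
Reagents that add atoms: none
Why: Grignard addition, Boc transfer to the benzylic alkoxide and loss of tert-butyl carbonate give the (E)-o-quinone methide at low temperature, and its inverse-demand hetero-Diels–Alder reaction with the cyclic enol ether joins the nucleophilic methyl-bearing carbon to C9′ and the oxygen-bearing carbon to the phenol oxygen through the endo transition state (ring oxygen under the heterodiene), which sets isobutyl cis to the furan ring and trans to the C4 methyl group, the cis ring fusion following from the cyclic enol ether.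

Step 5
Reactants: 9 (−)-menthone, (2S,5R)-2-isopropyl-5-methylcyclohexan-1-one
Product: 10 trimethyl{[(3R,6S)-6-isopropyl-3-methylcyclohex-1-en-1-yl]oxy}silane
Conditions: LiN(i-Pr)2, THF, −78 °C; Me3SiCl, −78 → 0 °C
Reagents that add atoms: chlorotrimethylsilane, C[Si](C)(C)Cl
Why: Kinetic deprotonation at the α-CH2 (not at the isopropyl-bearing CH) and O-silylation give the less substituted silyl enol ether; the methyl-bearing centre (later C10) comes unchanged from the chiral pool.

Step 6
Reactants: 8 furo-chroman acetal; 10 menthone silyl enol ether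
Product: 12 (3R)-6-isopropyl-3-methyl-2-{(3R)-3-[(1S)-1-(2-hydroxy-4,6-dimethoxyphenyl)-3-methylbutyl]-3-methyltetrahydrofuran-2-yl}cyclohexan-1-one (epimers at tetrahydrofuran C2; ring C2; ring C6), via aryl silyl ether 11 (not isolated)
Conditions: Me3SiOTf (0.3 equiv), 10 (1.5 equiv), CH2Cl2, −78 → −40 °C; aq. NaHCO3, then 1 M HCl, THF, 0 °C
Reagents that add atoms: none
Why: Mukaiyama-type addition of a silyl enol ether to a cyclic oxocarbenium ion: in the mixed aryl alkyl acetal the aryloxy group is the better leaving group and its loss leaves the oxygen-stabilised five-membered cation, which the enol silane attacks at C5 through its unsubstituted carbon (C1); the new centres C5 and C1 need no control because both become trigonal in step 8.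

Step 7
Reactants: 12 phenol tetrahydrofuranyl ketone
Product: 14 (3R)-2-{(2R)-1-acetoxy-2-[(1S)-1-(2-acetoxy-4,6-dimethoxyphenyl)-3-methylbutyl]-4-iodo-2-methylbutyl}-6-isopropyl-3-methylcyclohexan-1-one (epimers at the acetoxy-bearing carbon; ring C2; ring C6), via aryl acetate 13 (not isolated)
Conditions: Ac2O, pyridine, DMAP (cat.), CH2Cl2, rt; evaporate; then AcCl, NaI, MeCN, 0 °C → rt
Reagents that add atoms: acetic anhydride, CC(=O)OC(C)=O; acetyl chloride, CC(Cl)=O; sodium iodide, [Na+].[I-]
Why: Phenol acetylation and then acylative ether cleavage by acetyl iodide made in the flask: the tetrahydrofuran oxygen is acylated and iodide opens the oxonium ion by SN2 attack at the primary C2 (C5 is secondary, neopentylic and next to the ketone α-carbon), which gives the β-acetoxy ketone carrying the 2-iodoethyl arm.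

Step 8
Reactants: 14 β-acetoxy ketone aryl acetate iodide
Product: 17 spiro ketone: ArC5,ArC7-dimethoxy chroman cis-fused at C4–C5 to the cyclopentane; spiro at C1 to the 2-isopropyl-5-methylcyclohexanone ring whose carbonyl is C6 (C9′ S; C4 R; C5 S; C1 S; C10 R; C7 epimers), via enone phenoxide 15 (not isolated), via chroman enolate 16 (not isolated)
Conditions: KOt-Bu (3 equiv), THF/t-BuOH (5:1), −20 °C → rt; chromatography (separation from the diastereomer of the mirror-image series)
Reagents that add atoms: none
Why: tert-Butoxide removes the C5 acetate by E1cB elimination and the aryl acetate by acyl transfer, so that the phenoxide of 15 adds to C5 of the 2-alkylidenecyclohexanone (oxa-Michael) and the enolate thus formed at C1 (16) displaces iodide at C2 in an intramolecular SN2 reaction. The closest known reaction type is the Michael-initiated ring closure, ending in the classical intramolecular ketone alkylation that makes spiro[4.5]decanones. The pyran ring closes 6-exo-trig and the cyclopentane 5-(enolexo)-exo-tet. C5 is set under the control of quaternary C4, because the oxa-Michael step is reversible and only the adduct with C1 and the iodoethyl arm on the same face of the pyran closes readily to the cis-fused bicycle, while C1 is set by C10, because C2 enters the enolate face anti to the pseudoaxial C10 methyl group in the rotamer that turns C5–H toward C10 and lets K+ bridge the enolate oxygen and O1. The step needs loss of acetate from the first C1 enolate before that enolate can alkylate (β-acyloxy enolates fragment fast), alkylation of the enolate carbon C1 and not of the phenoxide oxygen (five- against seven-membered ring, soft iodide, protic co-solvent) and alkylation at C1 and not C7 (the enolate arises at C1 by the conjugate addition and a C7 enolate cannot reach C2), with base in excess so that the C7 epimers equilibrate to the one with pseudoequatorial isopropyl. The companion diastereomer that stems from the mirror-image cycloadduct should form by the same cascade and is removed by chromatography at this stage.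

Step 9
Reactants: 17 spiro ketone
Product: 18 enol triflate: as 17 with C6(OSO2CF3)=C7(isopropyl) in place of the ketone (C9′ S, C4 R, C5 S, C1 S, C10 R)
Conditions: KN(SiMe3)2, THF, −78 → 0 °C; PhNTf2, 0 °C → rt
Reagents that add atoms: N-phenylbis(trifluoromethanesulfonimide), O=S(=O)(N(c1ccccc1)S(=O)(=O)C(F)(F)F)C(F)(F)F
Why: The ketone has a single enolisable position (C7–H, since C1 is quaternary), so enolate O-triflation gives the C6=C7 enol triflate regiospecifically and the C7 epimers converge.

Step 10
Reactants: 18 enol triflate
Product: 19 dialdehyde: 18 with formyl groups at ArC6 and ArC8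
Conditions: Cl2CHOMe (6 equiv), TiCl4 (6 equiv), CH2Cl2, −78 → 0 °C; H2O
Reagents that add atoms: dichloromethyl methyl ether, COC(Cl)Cl; water, O
Why: Rieche formylation (Friedel–Crafts attack of the chloromethoxycarbenium ion, then hydrolysis) at the two free arene positions, each flanked by two oxygen substituents; the future alkene is masked as the electron-poor enol triflate, which should not protonate under the acidic conditions.

Step 11
Reactants: 19 dialdehyde dimethyl ether
Product: 20 diphenol: 19 with hydroxyl groups at ArC5 and ArC7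
Conditions: BCl3 (5 equiv), CH2Cl2, −78 → 0 °C; aqueous work-up
Reagents that add atoms: none
Why: Chelation-assisted cleavage of aryl methyl ethers ortho to a carbonyl group by BCl3 (chloride attacks the methyl group of the boron-bound ether); both methoxy groups are ortho to a formyl group, whereas the secondary, neopentylic O1–C5 bond resists SN2 attack.

Step 12
Reactants: 20 diphenol enol triflate
Product: 21 target CNP0121396.3 (C9′ S, C4 R, C5 S, C1 R, C10 R)
Conditions: Pd(OAc)2 (10 mol %), PPh3 (20 mol %), HCO2H (3 equiv), Et3N (6 equiv), DMF, 70 °C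
Reagents that add atoms: none
Why: Palladium-catalysed formate reduction of an enol triflate (oxidative addition of zerovalent palladium, formate-to-hydride exchange with loss of CO2, reductive elimination) replaces the triflate by hydrogen without moving the double bond, so the C6=C7 alkene appears only in this last, non-acidic step.

**Compound list**

1 | 3-methyldihydrofuran-2(3H)-one (α-methyl-γ-butyrolactone), racemic | CC1CCOC1=O | starting material
2 | 3-methyltetrahydrofuran-2-ol, mixture of stereoisomers | CC1CCOC1O | intermediate
3 | 4-methyl-2,3-dihydrofuran | CC1=COCC1 | intermediate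
4 | 2-hydroxy-4,6-dimethoxybenzaldehyde | COc1cc(O)c(C=O)c(OC)c1 | starting material
5 | tert-butyl (2-formyl-3,5-dimethoxyphenyl) carbonate | COc1cc(OC(=O)OC(C)(C)C)c(C=O)c(OC)c1 | intermediate
6 | isobutylmagnesium bromide | CC(C)C[Mg]Br | starting material
7 | (E)-3,5-dimethoxy-6-(3-methylbutylidene)cyclohexa-2,4-dien-1-one (o-quinone methide) | CC(C)C/C=C1/C(=O)C=C(OC)C=C1OC | intermediate
8 | rac-(3aR,4R,9aS)-4-isobutyl-5,7-dimethoxy-3a-methyl-2,3,3a,9a-tetrahydro-4H-furo[2,3-b]chromene (enantiomer shown leads to the target) | CC(C)C[C@@H]1c2c(OC)cc(OC)cc2O[C@H]2[C@]1(C)CCO2 | intermediate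
9 | (−)-menthone, (2S,5R)-2-isopropyl-5-methylcyclohexan-1-one | CC(C)[C@@H]1CC[C@@H](C)CC1=O | starting material
10 | trimethyl{[(3R,6S)-6-isopropyl-3-methylcyclohex-1-en-1-yl]oxy}silane | CC(C)[C@@H]1CC[C@@H](C)C=C1O[Si](C)(C)C | intermediate
11 | aryl trimethylsilyl ether of 12 | CC(C)C[C@H](c1c(OC)cc(OC)cc1O[Si](C)(C)C)[C@@]2(C)CCOC2C3C(=O)C(C(C)C)CC[C@H]3C | intermediate
12 | (3R)-6-isopropyl-3-methyl-2-{(3R)-3-[(1S)-1-(2-hydroxy-4,6-dimethoxyphenyl)-3-methylbutyl]-3-methyltetrahydrofuran-2-yl}cyclohexan-1-one, epimers at tetrahydrofuran C2, ring C2 and ring C6 | CC(C)C[C@H](c1c(OC)cc(OC)cc1O)[C@@]2(C)CCOC2C3C(=O)C(C(C)C)CC[C@H]3C | intermediate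
13 | aryl acetate of 12 | CC(C)C[C@H](c1c(OC)cc(OC)cc1OC(C)=O)[C@@]2(C)CCOC2C3C(=O)C(C(C)C)CC[C@H]3C | intermediate
14 | (3R)-2-{(2R)-1-acetoxy-2-[(1S)-1-(2-acetoxy-4,6-dimethoxyphenyl)-3-methylbutyl]-4-iodo-2-methylbutyl}-6-isopropyl-3-methylcyclohexan-1-one, epimers at the acetoxy carbon, ring C2 and ring C6 | CC(C)C[C@H](c1c(OC)cc(OC)cc1OC(C)=O)[C@@](C)(CCI)C(OC(C)=O)C2C(=O)C(C(C)C)CC[C@H]2C | intermediate
15 | potassium phenoxide of the (E)-2-alkylidene ketone formed from 14 by loss of both acetyl groups (C9′ and C4 as in 14, C10 R; alkene geometry immaterial) | CC(C)C[C@H](c1c(OC)cc(OC)cc1[O-])[C@@](C)(CCI)/C=C2/C(=O)C(C(C)C)CC[C@H]2C.[K+] | intermediate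
16 | potassium C1=C6 enolate of the chroman ketone after O1–C5 bond formation (C9′ S, C4 R, C5 S, C10 R; 2-iodoethyl arm on C4 cis to the C5 substituent) | CC(C)C[C@@H]1c2c(OC)cc(OC)cc2O[C@H](C3=C([O-])C(C(C)C)CC[C@H]3C)[C@]1(C)CCI.[K+] | intermediate
17 | spiro ketone (C9′ S, C4 R, C5 S, C1 S, C10 R; C7 epimers) | CC(C)C[C@@H]1c2c(OC)cc(OC)cc2O[C@H]2[C@]1(C)CC[C@@]21C(=O)C(C(C)C)CC[C@H]1C | intermediate
18 | enol triflate of 17 (C6–OTf, C6=C7) | CC(C)C[C@@H]1c2c(OC)cc(OC)cc2O[C@H]2[C@]1(C)CC[C@@]21C(OS(=O)(=O)C(F)(F)F)=C(C(C)C)CC[C@H]1C | intermediate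
19 | ArC6,ArC8-diformyl derivative of 18 | CC(C)C[C@@H]1c2c(OC)c(C=O)c(OC)c(C=O)c2O[C@H]2[C@]1(C)CC[C@@]21C(OS(=O)(=O)C(F)(F)F)=C(C(C)C)CC[C@H]1C | intermediate
20 | ArC5,ArC7-diphenol of 19 | CC(C)C[C@@H]1c2c(O)c(C=O)c(O)c(C=O)c2O[C@H]2[C@]1(C)CC[C@@]21C(OS(=O)(=O)C(F)(F)F)=C(C(C)C)CC[C@H]1C | intermediate
21 | CNP0121396.3 (C9′ S, C4 R, C5 S, C1 R, C10 R) | CC(C)C[C@@H]1c2c(O)c(C=O)c(O)c(C=O)c2O[C@H]2[C@]1(C)CC[C@@]21C=C(C(C)C)CC[C@H]1C | target

**Count**

Total steps: 12. Longest linear sequence: 10 steps (steps 1, 2, 4, 6, 7, 8, 9, 10, 11, 12).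

**Steps most likely to fail**

Step 8. The risk is O-alkylation of the phenoxide at C2 (a seven-membered aryl ether) outrunning the oxa-Michael/C-alkylation channel, or poor facial selectivity at C1. The fallback makes the C1–C2 bond by a reversible aldol addition, so no alkylating carbon is present. It sets out from 14: trimethylamine N-oxide in DMSO should oxidise the primary iodide to the aldehyde F1. K2CO3 in MeOH should then trigger elimination of the C5 acetate, methanolysis of the aryl acetate, oxa-Michael addition and intramolecular aldol addition of C1 to the C2 aldehyde, giving the spiro β-hydroxy ketone F2 under thermodynamic control. Burgess reagent (methyl N-(triethylammoniumsulfonyl)carbamate) should dehydrate it toward C3, since C1 is quaternary, to the cyclopentene F3. H2 over Pd/C (palladium on carbon) saturates C2=C3 and the route is rejoined at 17.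

Step 6. The risk is ionisation of the other acetal C–O bond (loss of the furan oxygen, attack on the chroman oxocarbenium ion), or slow attack at the neopentylic cation. The fallback uses the product of that mode and keeps the pyran ring from the cycloadduct. It sets out from 8: the same coupling would then give the chroman alcohol F4. I2, PPh3 and imidazole convert it to the iodide F5. KN(SiMe3)2 in THF (−78 → 0 °C) should close the cyclopentane by direct intramolecular enolate alkylation, with C5 equilibrated through reversible E1cB opening and oxa-Michael re-closure. The route is rejoined at 17.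

Step 10. The risk is incomplete second formylation of the deactivated mono-aldehyde, or Lewis-acid damage to the chroman. The fallback installs the aldehydes one at a time with a phenol-directed second formylation. It sets out from 18: Vilsmeier–Haack formylation (POCl3, DMF) should give mainly the ArC8 mono-aldehyde F6, the position next to the tied-back ring oxygen being the less hindered one. BCl3 frees the hydroxyl ortho to the aldehyde to give the ArC7 phenol F7. Ortho-formylation of its magnesium phenoxide (MgCl2, Et3N, paraformaldehyde, MeCN, reflux) should give the ArC6,ArC8 dialdehyde F8. BCl3 removes the last methyl ether and the route is rejoined at 20.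

Further compounds
F1 | step 8 | aldehyde analogue of 14 (C2 is CHO in place of CH2I) | CC(C)C[C@H](c1c(OC)cc(OC)cc1OC(C)=O)[C@@](C)(CC=O)C(OC(C)=O)C2C(=O)C(C(C)C)CC[C@H]2C
F2 | step 8 | spiro β-hydroxy ketone: 17 with a hydroxyl group on C2 (mixture at C2) | CC(C)C[C@@H]1c2c(OC)cc(OC)cc2O[C@H]2[C@]1(C)CC(O)[C@@]21C(=O)C(C(C)C)CC[C@H]1C
F3 | step 8 | cyclopentene: 17 with a C2=C3 double bond | CC(C)C[C@@H]1c2c(OC)cc(OC)cc2O[C@H]2[C@]1(C)C=C[C@@]21C(=O)C(C(C)C)CC[C@H]1C
F4 | step 6 | chroman alcohol: ArC5,ArC7-dimethoxy chroman with the 3-isopropyl-6-methyl-2-oxocyclohexyl group on C5 and methyl plus 2-hydroxyethyl on C4 (C9′ S, C4 R, C10 R; C5, C1, C7 mixed) | CC(C)C[C@@H]1c2c(OC)cc(OC)cc2OC(C3C(=O)C(C(C)C)CC[C@H]3C)[C@]1(C)CCO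
F5 | step 6 | iodide of F4 (2-iodoethyl on C4) | CC(C)C[C@@H]1c2c(OC)cc(OC)cc2OC(C3C(=O)C(C(C)C)CC[C@H]3C)[C@]1(C)CCI
F6 | step 10 | ArC8 mono-aldehyde of 18 | CC(C)C[C@@H]1c2c(OC)cc(OC)c(C=O)c2O[C@H]2[C@]1(C)CC[C@@]21C(OS(=O)(=O)C(F)(F)F)=C(C(C)C)CC[C@H]1C
F7 | step 10 | F6 with a free hydroxyl group at ArC7 | CC(C)C[C@@H]1c2c(OC)cc(O)c(C=O)c2O[C@H]2[C@]1(C)CC[C@@]21C(OS(=O)(=O)C(F)(F)F)=C(C(C)C)CC[C@H]1C
F8 | step 10 | ArC6,ArC8 dialdehyde with hydroxyl at ArC7 and methoxy at ArC5 | CC(C)C[C@@H]1c2c(OC)c(C=O)c(O)c(C=O)c2O[C@H]2[C@]1(C)CC[C@@]21C(OS(=O)(=O)C(F)(F)F)=C(C(C)C)CC[C@H]1C
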